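The earlier runs and the new flask are simulated for an exercise, noise included.

A ratio of 0.221 answers your quick question: this is r, the tail yield, the L gained per D lost late in a run. It comes from the birch run, in which D meets Q over the catalyst X and gives the product L. Between 10.0 min and 30.0 min, L rose from 39.9 % to 42.8 % while D fell from 16.4 % to 3.3 %, and r carries the scatter of 1 percentage point in those readings. So your hunch that leftover D is yield still to come pays little, because D late in the birch run returned L at r per unit of D, well below one for one.

the same everywhere: X 0.11 mol%

|  | D | Q | temperature | remark | time |
|---|---|---|---|---|---|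
| birch | 20 mM | 0.95 equiv | 90 °C | run made earlier |  |
| larch | 30 mM | 0.95 equiv | 90 °C | run made earlier |  |
| north | 20 mM | 0.950 equiv (fed, over 6.0 min) |  | the addition at 70 °C, then warmed to 90 °C; the feed brings no volume worth counting | 30 min |
| south-west | 20 mM | 0.950 equiv (fed, over 6.0 min) | 90 °C | all else is in the flask from the start; the feed brings no volume worth counting | 30 min |
| west | 20 mM (fed, over 6.0 min) | 0.950 equiv | 90 °C | all else is in the flask from the start; the feed brings no volume worth counting | 30 min |
| north-west | 20 mM | 0.950 equiv (fed, over 40 s) | 90 °C | all else is in the flask from the start; the feed brings no volume worth counting | 30 min |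
| south | 20 mM | 0.950 equiv |  | everything together at the start at 70 °C, warmed to 90 °C at 6.0 min | 30 min |

- birch (time / min: L / %, D / %): 4.00: 27.8, 30.9; 10.0: 39.9, 16.4; 20.0: 41.9, 7.5; 30.0: 42.8, 3.3
- larch (time / min: L / %, D / %): 0.667: 6.8, 67.6; 1.50: 16.7, 44.5; 4.00: 40.1, 19.0; 10.0: 50.3, 8.9

(each reading ± 1 percentage point)

- the earlier runs do not show what temperature does; that part of a forecast is a guess

* the best flask by amount of L, in percent of the D charged; "all alike" if 1.5 percentage points covers them all (north / south-west / west / north-west / south / all alike)
* amount of L at the end, in percent of the D charged, north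
* amount of L at the end, in percent of the D charged, south-west
* amount of L at the end, in percent of the D charged, west
* amount of L at the end, in percent of the D charged, north-west
* amount of L at the end, in percent of the D charged, south

My reckoning for the L at which the birch run stops is then its last L plus r times its last D, which gives 43.5 %. North-west takes in Q over 40 s, a feed shorter than the wait to the first birch reading at 4.00 min, so I count north-west as birch, and 43.5 % is my number for it. For the other flasks r gives no number, since it prices only the D left at the end.

The forecast, which reasons that “Feeding Q into waiting D and X should limit the early wasteful burst”, names south-west as best, with north 47 %, south-west 50 %, west 35 %, north-west 43 % and south 44 %.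

The flasks give north 51.4 %, south-west 47.0 %, west 31.7 %, north-west 43.4 % and south 53.7 %, so the best is south.

    Q + Z → X + L (k = 180 /M/s, Ea = 42.0 kJ/mol)
    D + X → X + G (k = 450 /M/s, Ea = 37.0 kJ/mol)
    D + G → J (k = 0.0960 /M/s, Ea = 64.0 kJ/mol)
    X + G ⇌ Z (K = 3100 /M, k = 530 /M/s, Ea = 51.0 kJ/mol, ΔH = −38.0 kJ/mol)
    Q → E (k = 0.00290 /s, Ea = 115 kJ/mol)
    (constants at 90 °C)

South, the best flask, stands at 30.0 min with 3.11 % of D but 0.00702 % of the charge of Q, the limiting reagent. The reckoning by r prices that D at 0.69 points of L. But ten times the time adds less than that price, 0.0037 points, to L in south, which stays at 53.7 %, while D falls to 0 % and J, counted by the two D it holds, climbs from 20.2 % to 22.8 %. West ends with more D than south, 7.54 %, priced by r at 1.7 points of L. Ten times the time leaves L in west at 31.7 % and lifts J from 33.8 % to 41.1 %.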